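Retrosynthesis: the five free phenols are carried as benzyl ethers. The cuts are, in order: the flavanone C2–aryl bond; the pyranone carbons C2, C3 and C4 of the flavanone, stripped from ring D back to a phenol; the isoflavan O1–C2 ether bond; the C3–C4 and O1–C2(acyl) bonds of ring C together, as a dihydrocoumarin; and the C4–C6 diaryl bond, as a carbinol.
Enabling feature: isoflavan C4 bears ring A, whose oxygen O1 sits on the ortho carbon C8a, so O1–C8a–C4a–C4 is a masked o-quinone methide, while the neighbouring C3 with ring B and C2 is a masked arylacetic acid. Flavanone C6 is para to the C8a oxygen of ring D, so ring D can be carried as a locally symmetric 2,6-bis(benzyloxy)-4-silyloxyphenyl group until its pyranone is built.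
Forward: rings A, B and D are bought. Ring D is joined to the aldehyde carbon of ring A (the future C4), and ring C closes in step 9 as a lactone, which is reduced and reclosed as the pyran.
The silyl ether on ring D is then removed, the flavanone pyranone is built on that oxygen by way of an o-hydroxyacetophenone and a chromone, and the 4-hydroxyphenyl group is added last.
Stereochemistry: C3 and C4 (3R,4S, trans) come from the chiral isothiourea in step 9. Flavanone C2 (S) comes from the chiral pyridine-oxazoline ligand on palladium in step 17, after which only neutral hydrogenolysis follows.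

Key step: step 9

Assumption: the sense of induction in step 9 follows the accepted model for isothiourea-bound (Z)-ammonium enolates (attack remote from the catalyst phenyl group, anti pairing with an (E)-oxadiene) and that of step 17 follows the cyclohexenone series; if a model substrate showed the opposite sense, the enantiomeric catalyst or ligand would be used.

Step 1
Reactants: 1 3,5-bis(benzyloxy)phenol
Product: 2 [3,5-bis(benzyloxy)phenoxy]triisopropylsilane
Conditions: TIPSCl (1.2 equiv), imidazole (2.5 equiv), DMF, rt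
Reagents that add atoms: chlorotriisopropylsilane, CC(C)[Si](Cl)(C(C)C)C(C)C
Why: Imidazole-mediated O-silylation of the only phenol; the triisopropylsilyl group marks the oxygen that will become the flavanone ring oxygen and shields the two ring carbons beside it.

Step 2
Reactants: 2 [3,5-bis(benzyloxy)phenoxy]triisopropylsilane
Product: 3 [3,5-bis(benzyloxy)-4-bromophenoxy]triisopropylsilane
Conditions: NBS (1.0 equiv), CH2Cl2, -40 °C to 0 °C, dark
Reagents that add atoms: N-bromosuccinimide, O=C1CCC(=O)N1Br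
Why: Electrophilic aromatic bromination; the three free ring carbons are electronically alike (each is ortho or para to all three oxygens), so the bulky silyl ether should steer bromine to the carbon between the two benzyloxy groups, and one equivalent of NBS at low temperature guards against a second bromination.

Step 3
Reactants: 3 [3,5-bis(benzyloxy)-4-bromophenoxy]triisopropylsilane; 4 4-(benzyloxy)-2-hydroxybenzaldehyde
Product: 7 rac-5-(benzyloxy)-2-[{2,6-bis(benzyloxy)-4-[(triisopropylsilyl)oxy]phenyl}(hydroxy)methyl]phenol, via sodium phenoxide 5 (not isolated), via aryllithium 6 (not isolated)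
Conditions: (a) 4, NaH (1.05 equiv), THF, 0 °C; (b) 3 (1.1 equiv), n-BuLi (1.1 equiv), THF, -78 °C; (c) solution of 5 added to 6, -78 °C to 0 °C; aq NH4Cl
Reagents that add atoms: none
Why: Bromine-lithium exchange at -78 °C is far faster than benzylic deprotonation of the benzyl ethers, and the aryllithium then undergoes 1,2-addition to the aldehyde of the preformed phenoxide (as aryl Grignard reagents add to salicylaldehydes); the new carbinol centre is racemic and is erased when the methide is formed.

Step 4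
Reactants: 7 rac-5-(benzyloxy)-2-[{2,6-bis(benzyloxy)-4-[(triisopropylsilyl)oxy]phenyl}(hydroxy)methyl]phenol
Product: 8 rac-5-(benzyloxy)-2-[{2,6-bis(benzyloxy)-4-[(triisopropylsilyl)oxy]phenyl}(4-methylbenzenesulfonyl)methyl]phenol
Conditions: p-TolSO2H (1.5 equiv), CH2Cl2, 4 Å MS, rt
Reagents that add atoms: 4-methylbenzenesulfinic acid, Cc1ccc(cc1)S(=O)O
Why: Acid-promoted SN1 substitution: the doubly donor-stabilised benzhydrylic cation (a protonated o-quinone methide) is captured at sulfur by the sulfinate, giving the 2-(sulfonylmethyl)phenol that is the standard storable precursor of o-quinone methides.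

Step 5
Reactants: 9 2,6-dimethoxyphenol
Product: 10 2-(benzyloxy)-1,3-dimethoxybenzene
Conditions: BnBr (1.2 equiv), K2CO3 (2 equiv), DMF, 60 °C
Reagents that add atoms: benzyl bromide, BrCc1ccccc1
Why: Williamson ether synthesis on the hindered but acidic phenol.

Step 6
Reactants: 10 2-(benzyloxy)-1,3-dimethoxybenzene
Product: 11 2-(benzyloxy)-4-bromo-1,3-dimethoxybenzene
Conditions: NBS (1.05 equiv), MeCN, 0 °C to rt
Reagents that add atoms: N-bromosuccinimide, O=C1CCC(=O)N1Br
Why: Electrophilic aromatic bromination of a pyrogallol triether, which goes to C4 (para to one methoxy group and ortho to the other) and not to C5, which is activated only by the para benzyloxy group.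

Step 7
Reactants: 11 2-(benzyloxy)-4-bromo-1,3-dimethoxybenzene
Product: 12 ethyl 2-[3-(benzyloxy)-2,4-dimethoxyphenyl]acetate
Conditions: BrZnCH2CO2Et (1.5 equiv), Pd2(dba)3 (2 mol %), 2-dicyclohexylphosphino-2',4',6'-triisopropylbiphenyl (XPhos, 8 mol %), THF, 65 °C
Reagents that add atoms: (2-ethoxy-2-oxoethyl)zinc bromide, CCOC(=O)C[Zn]Br
Why: Negishi-type cross-coupling of a Reformatsky reagent (palladium-catalysed alpha-arylation of an ester zinc enolate): oxidative addition of zerovalent palladium to the aryl bromide, transmetalation and reductive elimination, with the bulky biaryl phosphine coping with the ortho methoxy group.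

Step 8
Reactants: 12 ethyl 2-[3-(benzyloxy)-2,4-dimethoxyphenyl]acetate
Product: 13 2-[3-(benzyloxy)-2,4-dimethoxyphenyl]acetic acid
Conditions: LiOH·H2O (3 equiv), THF-MeOH-H2O, rt; then 1 M HCl
Reagents that add atoms: lithium hydroxide, [Li+].[OH-]
Why: Ester saponification; the benzyl and methyl ethers are inert to aqueous base.

Step 9
Reactants: 8 rac-5-(benzyloxy)-2-[{2,6-bis(benzyloxy)-4-[(triisopropylsilyl)oxy]phenyl}(4-methylbenzenesulfonyl)methyl]phenol; 13 2-[3-(benzyloxy)-2,4-dimethoxyphenyl]acetic acid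
Product: 16 (3R,4S)-7-(benzyloxy)-3-[3-(benzyloxy)-2,4-dimethoxyphenyl]-4-{2,6-bis(benzyloxy)-4-[(triisopropylsilyl)oxy]phenyl}chroman-2-one, via pivalic mixed anhydride 14 (not isolated), via o-quinone methide 15 (not isolated)
Conditions: (a) 8, Cs2CO3 (2 equiv), CH2Cl2, rt, then cannula filtration; (b) 13 (1.5 equiv), t-BuCOCl (1.5 equiv), i-Pr2NEt (1.5 equiv), CH2Cl2, 0 °C; (c) solutions combined, (2S,3R)-3-isopropyl-2-phenyl-3,4-dihydro-2H-benzo[4,5]thiazolo[3,2-a]pyrimidine (HyperBTM, 10 mol %), i-Pr2NEt (1.5 equiv), -40 °C to rt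
Reagents that add atoms: none
Why: The isothiourea is acylated by anhydride 14, the acyl ammonium ion is deprotonated to a (Z)-ammonium enolate held coplanar with the catalyst by its 1,5 oxygen-sulfur contact, this enolate adds through the face remote from the catalyst phenyl group to the exocyclic carbon of methide 15 with rearomatisation of ring A, and the ring A phenoxide so formed attacks the acyl ammonium carbon and frees the catalyst. The closest known reaction type is the isothiourea-catalysed Michael addition-lactonisation (formal [4+2] annulation) of arylacetic acid derived ammonium enolates with o-quinone methides to give 3,4-disubstituted dihydrocoumarins, applied here to a methide whose carbon carries a 2,6-dioxygenated aryl group. Ring C is the only ring closed: the C3-C4 bond is made intermolecularly and the O1-C2 bond by 6-exo-trig attack of the phenoxide on the acyl ammonium carbonyl. C3 is controlled by the catalyst, whose C2 phenyl group shields one face of the bound enolate, and C4 by the relative topicity of the addition, the enolate aryl group and the methide aryl group taking the anti arrangement usual for (Z)-ammonium enolates and (E)-oxadienes, so that the (3R,4S) trans lactone is expected with the (2S,3R) catalyst. The step needs enantioface control at the enolate together with high anti selectivity in the bond-forming event, because a cis lactone would carry the wrong C4 configuration and would end as the enantiomeric trans lactone if the amine epimerised its acidic C3-H; the first is secured by the oxygen-sulfur lock, the second by the single (E) geometry that the two ortho benzyloxy groups of ring D impose on 15 and by the trans lactone being also the thermodynamic isomer. The 3-benzyloxy group and the trioxygenated ring D should make 15 persistent and leave it one electrophilic carbon only, at the price of lower electrophilicity and crowding, which is the accepted risk of the step.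

Step 10
Reactants: 16 (3R,4S)-7-(benzyloxy)-3-[3-(benzyloxy)-2,4-dimethoxyphenyl]-4-{2,6-bis(benzyloxy)-4-[(triisopropylsilyl)oxy]phenyl}chroman-2-one
Product: 17 (2R,3S)-3-[4-(benzyloxy)-2-hydroxyphenyl]-2-[3-(benzyloxy)-2,4-dimethoxyphenyl]-3-{2,6-bis(benzyloxy)-4-[(triisopropylsilyl)oxy]phenyl}propan-1-ol
Conditions: LiBH4 (3 equiv), THF, 0 °C to rt; aq NH4Cl
Reagents that add atoms: none
Why: Hydride reduction of an aryl ester (lactone) to the primary alcohol with release of the ring A phenol; LiBH4 leaves silyl and benzyl ethers alone, and the intermediate aldehyde is reduced faster than it can enolise, so C3 and C4 are unchanged.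

Step 11
Reactants: 17 (2R,3S)-3-[4-(benzyloxy)-2-hydroxyphenyl]-2-[3-(benzyloxy)-2,4-dimethoxyphenyl]-3-{2,6-bis(benzyloxy)-4-[(triisopropylsilyl)oxy]phenyl}propan-1-ol
Product: 18 (3R,4S)-7-(benzyloxy)-3-[3-(benzyloxy)-2,4-dimethoxyphenyl]-4-{2,6-bis(benzyloxy)-4-[(triisopropylsilyl)oxy]phenyl}chromane
Conditions: PPh3 (1.5 equiv), DIAD (1.5 equiv), THF, 0 °C to rt
Reagents that add atoms: none
Why: Mitsunobu cycloetherification: the only free phenol displaces the activated primary alcohol in a 6-exo-tet closure at the non-stereogenic C2, so neither stereocentre is involved.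

Step 12
Reactants: 18 (3R,4S)-7-(benzyloxy)-3-[3-(benzyloxy)-2,4-dimethoxyphenyl]-4-{2,6-bis(benzyloxy)-4-[(triisopropylsilyl)oxy]phenyl}chromane
Product: 19 3,5-bis(benzyloxy)-4-{(3R,4S)-7-(benzyloxy)-3-[3-(benzyloxy)-2,4-dimethoxyphenyl]chroman-4-yl}phenol
Conditions: Bu4NF (1.2 equiv), THF, 0 °C; aq NH4Cl
Reagents that add atoms: none
Why: Fluoride-induced cleavage of the aryl silyl ether, driven by the Si-F bond, frees the single phenol of the molecule, the one on ring D para to the isoflavan unit.

Step 13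
Reactants: 19 3,5-bis(benzyloxy)-4-{(3R,4S)-7-(benzyloxy)-3-[3-(benzyloxy)-2,4-dimethoxyphenyl]chroman-4-yl}phenol
Product: 20 4,6-bis(benzyloxy)-5-{(3R,4S)-7-(benzyloxy)-3-[3-(benzyloxy)-2,4-dimethoxyphenyl]chroman-4-yl}-2-hydroxybenzaldehyde
Conditions: MgCl2 (3 equiv), Et3N (6 equiv), (CH2O)n (10 equiv), MeCN, 80 °C
Reagents that add atoms: paraformaldehyde (as formaldehyde), C=O
Why: Magnesium-mediated ortho-formylation (Casnati-Skattebøl reaction): the magnesium phenoxide delivers formaldehyde to the ortho carbon and the hydroxymethyl intermediate is oxidised by a second formaldehyde, so only the phenolic ring reacts, and its two ortho carbons are constitutionally equivalent.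

Step 14
Reactants: 20 4,6-bis(benzyloxy)-5-{(3R,4S)-7-(benzyloxy)-3-[3-(benzyloxy)-2,4-dimethoxyphenyl]chroman-4-yl}-2-hydroxybenzaldehyde
Product: 21 3,5-bis(benzyloxy)-4-{(3R,4S)-7-(benzyloxy)-3-[3-(benzyloxy)-2,4-dimethoxyphenyl]chroman-4-yl}-2-(1-hydroxyethyl)phenol (both epimers at the new carbinol carbon)
Conditions: MeMgBr (3.5 equiv), THF, -20 °C to 0 °C; aq NH4Cl
Reagents that add atoms: methylmagnesium bromide, C[Mg]Br
Why: Grignard addition to the aldehyde after the first equivalent has deprotonated the phenol; the new carbinol centre forms as both epimers, which is of no consequence because it is oxidised in the next step.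

Step 15
Reactants: 21 3,5-bis(benzyloxy)-4-{(3R,4S)-7-(benzyloxy)-3-[3-(benzyloxy)-2,4-dimethoxyphenyl]chroman-4-yl}-2-(1-hydroxyethyl)phenol
Product: 22 1-[2,4-bis(benzyloxy)-3-{(3R,4S)-7-(benzyloxy)-3-[3-(benzyloxy)-2,4-dimethoxyphenyl]chroman-4-yl}-6-hydroxyphenyl]ethan-1-one
Conditions: MnO2 (activated, 20 equiv), CH2Cl2, rt
Reagents that add atoms: none
Why: Manganese dioxide oxidation of a benzylic alcohol under neutral conditions, which avoids the acid that would ionise the o-hydroxybenzylic alcohol and gives the hydrogen-bonded o-hydroxyacetophenone.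

Step 16
Reactants: 22 1-[2,4-bis(benzyloxy)-3-{(3R,4S)-7-(benzyloxy)-3-[3-(benzyloxy)-2,4-dimethoxyphenyl]chroman-4-yl}-6-hydroxyphenyl]ethan-1-one
Product: 24 5,7-bis(benzyloxy)-6-{(3R,4S)-7-(benzyloxy)-3-[3-(benzyloxy)-2,4-dimethoxyphenyl]chroman-4-yl}-4H-chromen-4-one, via enaminone 23 (not isolated)
Conditions: Me2NCH(OMe)2 (3 equiv), toluene, 95 °C; evaporate; then AcOH, 70 °C
Reagents that add atoms: N,N-dimethylformamide dimethyl acetal, COC(OC)N(C)C
Why: Enaminone route to chromones: the amide acetal condenses with the methyl ketone, and in acetic acid the phenol adds to the enaminone beta carbon and dimethylamine is lost (6-endo closure by addition-elimination), which places the ring oxygen on the formerly silylated oxygen.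

Step 17
Reactants: 24 5,7-bis(benzyloxy)-6-{(3R,4S)-7-(benzyloxy)-3-[3-(benzyloxy)-2,4-dimethoxyphenyl]chroman-4-yl}-4H-chromen-4-one; 25 [4-(benzyloxy)phenyl]boronic acid
Product: 26 (2S)-5,7-bis(benzyloxy)-2-[4-(benzyloxy)phenyl]-6-{(3R,4S)-7-(benzyloxy)-3-[3-(benzyloxy)-2,4-dimethoxyphenyl]chroman-4-yl}chroman-4-one
Conditions: 25 (2 equiv), Pd(OCOCF3)2 (10 mol %), (R)-4-tert-butyl-2-(pyridin-2-yl)-4,5-dihydrooxazole (12 mol %), NH4PF6 (30 mol %), H2O (5 equiv), ClCH2CH2Cl, 60 °C
Reagents that add atoms: none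
Why: Palladium-catalysed asymmetric conjugate addition of an arylboronic acid to a chromone: transmetalation to cationic divalent palladium, enantioface-selective insertion of the C2-C3 double bond under control of the pyridine-oxazoline ligand and protonation of the palladium enolate by water should set C2 as (S) without base, so the flavanone cannot racemise by ring opening, and the remote isoflavan centres play no part.

Step 18
Reactants: 26 (2S)-5,7-bis(benzyloxy)-2-[4-(benzyloxy)phenyl]-6-{(3R,4S)-7-(benzyloxy)-3-[3-(benzyloxy)-2,4-dimethoxyphenyl]chroman-4-yl}chroman-4-one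
Product: 27 (2S)-5,7-dihydroxy-6-[(3R,4S)-7-hydroxy-3-(3-hydroxy-2,4-dimethoxyphenyl)chroman-4-yl]-2-(4-hydroxyphenyl)chroman-4-one (CNP0267463.1)
Conditions: H2 (1 atm), 10% Pd/C, EtOAc-MeOH (1:1), rt
Reagents that add atoms: none
Why: Catalytic hydrogenolysis of five aryl benzyl ethers at ambient temperature and pressure, neutral conditions under which the methyl ethers, the aryl ketone and the base-labile flavanone C2 centre should persist; the reaction is stopped at full debenzylation to keep the benzylic C2-O bond of the flavanone intact.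

Compound list
1 | 3,5-bis(benzyloxy)phenol | Oc1cc(OCc2ccccc2)cc(OCc2ccccc2)c1 | starting material
2 | [3,5-bis(benzyloxy)phenoxy]triisopropylsilane | CC(C)[Si](Oc1cc(OCc2ccccc2)cc(OCc2ccccc2)c1)(C(C)C)C(C)C | intermediate
3 | [3,5-bis(benzyloxy)-4-bromophenoxy]triisopropylsilane | CC(C)[Si](Oc1cc(OCc2ccccc2)c(Br)c(OCc2ccccc2)c1)(C(C)C)C(C)C | intermediate
4 | 4-(benzyloxy)-2-hydroxybenzaldehyde | O=Cc1ccc(OCc2ccccc2)cc1O | starting material
5 | sodium 5-(benzyloxy)-2-formylphenolate | [Na+].[O-]c1cc(OCc2ccccc2)ccc1C=O | intermediate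
6 | {2,6-bis(benzyloxy)-4-[(triisopropylsilyl)oxy]phenyl}lithium | [Li]c1c(OCc2ccccc2)cc(O[Si](C(C)C)(C(C)C)C(C)C)cc1OCc1ccccc1 | intermediate
7 | rac-5-(benzyloxy)-2-[{2,6-bis(benzyloxy)-4-[(triisopropylsilyl)oxy]phenyl}(hydroxy)methyl]phenol | OC(c1ccc(OCc2ccccc2)cc1O)c1c(OCc2ccccc2)cc(O[Si](C(C)C)(C(C)C)C(C)C)cc1OCc1ccccc1 | intermediate
8 | rac-5-(benzyloxy)-2-[{2,6-bis(benzyloxy)-4-[(triisopropylsilyl)oxy]phenyl}(4-methylbenzenesulfonyl)methyl]phenol | Cc1ccc(cc1)S(=O)(=O)C(c1ccc(OCc2ccccc2)cc1O)c1c(OCc2ccccc2)cc(O[Si](C(C)C)(C(C)C)C(C)C)cc1OCc1ccccc1 | intermediate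
9 | 2,6-dimethoxyphenol | COc1cccc(OC)c1O | starting material
10 | 2-(benzyloxy)-1,3-dimethoxybenzene | COc1cccc(OC)c1OCc1ccccc1 | intermediate
11 | 2-(benzyloxy)-4-bromo-1,3-dimethoxybenzene | COc1ccc(Br)c(OC)c1OCc1ccccc1 | intermediate
12 | ethyl 2-[3-(benzyloxy)-2,4-dimethoxyphenyl]acetate | CCOC(=O)Cc1ccc(OC)c(OCc2ccccc2)c1OC | intermediate
13 | 2-[3-(benzyloxy)-2,4-dimethoxyphenyl]acetic acid | COc1ccc(CC(=O)O)c(OC)c1OCc1ccccc1 | intermediate
14 | 2-[3-(benzyloxy)-2,4-dimethoxyphenyl]acetic 2,2-dimethylpropanoic anhydride | COc1ccc(CC(=O)OC(=O)C(C)(C)C)c(OC)c1OCc1ccccc1 | intermediate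
15 | (6E)-3-(benzyloxy)-6-{2,6-bis(benzyloxy)-4-[(triisopropylsilyl)oxy]benzylidene}cyclohexa-2,4-dien-1-one | O=C1C=C(OCc2ccccc2)C=C/C1=C\c1c(OCc2ccccc2)cc(O[Si](C(C)C)(C(C)C)C(C)C)cc1OCc1ccccc1 | intermediate
16 | (3R,4S)-7-(benzyloxy)-3-[3-(benzyloxy)-2,4-dimethoxyphenyl]-4-{2,6-bis(benzyloxy)-4-[(triisopropylsilyl)oxy]phenyl}chroman-2-one | COc1ccc([C@@H]2C(=O)Oc3cc(OCc4ccccc4)ccc3[C@H]2c2c(OCc3ccccc3)cc(O[Si](C(C)C)(C(C)C)C(C)C)cc2OCc2ccccc2)c(OC)c1OCc1ccccc1 | intermediate
17 | (2R,3S)-3-[4-(benzyloxy)-2-hydroxyphenyl]-2-[3-(benzyloxy)-2,4-dimethoxyphenyl]-3-{2,6-bis(benzyloxy)-4-[(triisopropylsilyl)oxy]phenyl}propan-1-ol | COc1ccc([C@H](CO)[C@@H](c2ccc(OCc3ccccc3)cc2O)c2c(OCc3ccccc3)cc(O[Si](C(C)C)(C(C)C)C(C)C)cc2OCc2ccccc2)c(OC)c1OCc1ccccc1 | intermediate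
18 | (3R,4S)-7-(benzyloxy)-3-[3-(benzyloxy)-2,4-dimethoxyphenyl]-4-{2,6-bis(benzyloxy)-4-[(triisopropylsilyl)oxy]phenyl}chromane | COc1ccc([C@@H]2COc3cc(OCc4ccccc4)ccc3[C@H]2c2c(OCc3ccccc3)cc(O[Si](C(C)C)(C(C)C)C(C)C)cc2OCc2ccccc2)c(OC)c1OCc1ccccc1 | intermediate
19 | 3,5-bis(benzyloxy)-4-{(3R,4S)-7-(benzyloxy)-3-[3-(benzyloxy)-2,4-dimethoxyphenyl]chroman-4-yl}phenol | COc1ccc([C@@H]2COc3cc(OCc4ccccc4)ccc3[C@H]2c2c(OCc3ccccc3)cc(O)cc2OCc2ccccc2)c(OC)c1OCc1ccccc1 | intermediate
20 | 4,6-bis(benzyloxy)-5-{(3R,4S)-7-(benzyloxy)-3-[3-(benzyloxy)-2,4-dimethoxyphenyl]chroman-4-yl}-2-hydroxybenzaldehyde | COc1ccc([C@@H]2COc3cc(OCc4ccccc4)ccc3[C@H]2c2c(OCc3ccccc3)cc(O)c(C=O)c2OCc2ccccc2)c(OC)c1OCc1ccccc1 | intermediate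
21 | 3,5-bis(benzyloxy)-4-{(3R,4S)-7-(benzyloxy)-3-[3-(benzyloxy)-2,4-dimethoxyphenyl]chroman-4-yl}-2-(1-hydroxyethyl)phenol (both carbinol epimers) | COc1ccc([C@@H]2COc3cc(OCc4ccccc4)ccc3[C@H]2c2c(OCc3ccccc3)cc(O)c(C(C)O)c2OCc2ccccc2)c(OC)c1OCc1ccccc1 | intermediate
22 | 1-[2,4-bis(benzyloxy)-3-{(3R,4S)-7-(benzyloxy)-3-[3-(benzyloxy)-2,4-dimethoxyphenyl]chroman-4-yl}-6-hydroxyphenyl]ethan-1-one | COc1ccc([C@@H]2COc3cc(OCc4ccccc4)ccc3[C@H]2c2c(OCc3ccccc3)cc(O)c(C(C)=O)c2OCc2ccccc2)c(OC)c1OCc1ccccc1 | intermediate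
23 | (2E)-1-[2,4-bis(benzyloxy)-3-{(3R,4S)-7-(benzyloxy)-3-[3-(benzyloxy)-2,4-dimethoxyphenyl]chroman-4-yl}-6-hydroxyphenyl]-3-(dimethylamino)prop-2-en-1-one | COc1ccc([C@@H]2COc3cc(OCc4ccccc4)ccc3[C@H]2c2c(OCc3ccccc3)cc(O)c(C(=O)/C=C/N(C)C)c2OCc2ccccc2)c(OC)c1OCc1ccccc1 | intermediate
24 | 5,7-bis(benzyloxy)-6-{(3R,4S)-7-(benzyloxy)-3-[3-(benzyloxy)-2,4-dimethoxyphenyl]chroman-4-yl}-4H-chromen-4-one | COc1ccc([C@@H]2COc3cc(OCc4ccccc4)ccc3[C@H]2c2c(OCc3ccccc3)cc3occc(=O)c3c2OCc2ccccc2)c(OC)c1OCc1ccccc1 | intermediate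
25 | [4-(benzyloxy)phenyl]boronic acid | OB(O)c1ccc(OCc2ccccc2)cc1 | starting material
26 | (2S)-5,7-bis(benzyloxy)-2-[4-(benzyloxy)phenyl]-6-{(3R,4S)-7-(benzyloxy)-3-[3-(benzyloxy)-2,4-dimethoxyphenyl]chroman-4-yl}chroman-4-one | COc1ccc([C@@H]2COc3cc(OCc4ccccc4)ccc3[C@H]2c2c(OCc3ccccc3)cc3c(c2OCc2ccccc2)C(=O)C[C@@H](c2ccc(OCc4ccccc4)cc2)O3)c(OC)c1OCc1ccccc1 | intermediate
27 | (2S)-5,7-dihydroxy-6-[(3R,4S)-7-hydroxy-3-(3-hydroxy-2,4-dimethoxyphenyl)chroman-4-yl]-2-(4-hydroxyphenyl)chroman-4-one (CNP0267463.1) | COc1ccc([C@@H]2COc3cc(O)ccc3[C@H]2c2c(O)cc3c(c2O)C(=O)C[C@@H](c2ccc(O)cc2)O3)c(OC)c1O | target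

Total step count: 18 steps.
Longest linear sequence: 14 steps (steps 1, 2, 3, 4 and 9 to 18 from compound 1; equally steps 5 to 18 from compound 9).

Steps most likely to fail

Step 9. The enolate may fail to reach the crowded, electron-rich methide carbon before the acyl ammonium ion decays, or the addition may proceed with poor face or anti selectivity. The fallback replaces the catalyst by a stoichiometric chiral auxiliary; it sets out from acid 13 and sulfone 8 and comes back to the route at lactone 16.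
- Acid 13 is converted through its mixed anhydride 14 (t-BuCOCl, Et3N, THF, -20 °C) and lithiated (R)-4-benzyloxazolidin-2-one into (R)-4-benzyl-3-{2-[3-(benzyloxy)-2,4-dimethoxyphenyl]acetyl}oxazolidin-2-one F1.
- NaN(SiMe3)2 in THF at -78 °C should give the chelated sodium (Z)-enolate of this imide F2. A filtered solution of methide 15 (from 8 and Cs2CO3, as in step 9) is then added.
- Michael addition on the enolate face remote from the benzyl group should give, after protonation, (R)-4-benzyl-3-[(2R,3S)-3-[4-(benzyloxy)-2-hydroxyphenyl]-2-[3-(benzyloxy)-2,4-dimethoxyphenyl]-3-{2,6-bis(benzyloxy)-4-[(triisopropylsilyl)oxy]phenyl}propanoyl]oxazolidin-2-one F3. All its stereoisomers are diastereomers, so they can be separated by chromatography.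
- Catalytic DBU in CH2Cl2 then lets the ring A phenol close on the exocyclic imide carbonyl with loss of the auxiliary, which gives 16.

Step 17. Insertion into the electron-rich chromone, crowded by its 5-benzyloxy and 6-isoflavanyl groups, may be slow, so that protodeboronation of 25 outruns the addition or the enantioface control is poor. The fallback builds the flavanone from the chalcone; it sets out from acetophenone 22 and comes back to the route at 26.
- Claisen-Schmidt condensation of 22 with 4-(benzyloxy)benzaldehyde (KOH, EtOH-THF, rt) should give (2E)-1-[2,4-bis(benzyloxy)-3-{(3R,4S)-7-(benzyloxy)-3-[3-(benzyloxy)-2,4-dimethoxyphenyl]chroman-4-yl}-6-hydroxyphenyl]-3-[4-(benzyloxy)phenyl]prop-2-en-1-one F4.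
- NaOAc in refluxing EtOH then closes the pyranone by intramolecular oxa-Michael addition, which gives 26 together with its C2 epimer, the (2R)-flavanone F5.
- The isoflavan unit makes these two diastereomers, so they can be separated by chromatography (preparative HPLC if needed). The unwanted epimer is returned to the chalcone-flavanone equilibrium under the same basic conditions.

Step 2. Bromine may enter beside the silyl ether, or a second bromination may occur on the very electron-rich ring. The fallback avoids the halide; it sets out from silyl ether 2 and comes back to the route at carbinol 7, and it makes no new compound (entry F0).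
- Treatment of 2 with n-BuLi in THF at 0 °C should effect directed ortho-lithiation at the carbon flanked by the two benzyloxy groups, the only position activated by two directing groups and not shielded by the silyl group. This gives aryllithium 6 directly.
- Aryllithium 6 is added to phenoxide 5 as in step 3.
- The risk of this fallback is competing benzylic metalation with Wittig rearrangement; it is limited by the use of n-BuLi and not t-BuLi, and by keeping the temperature at or below 0 °C.

Further compounds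
F1 | step 9 | (R)-4-benzyl-3-{2-[3-(benzyloxy)-2,4-dimethoxyphenyl]acetyl}oxazolidin-2-one | COc1ccc(CC(=O)N2[C@H](Cc3ccccc3)COC2=O)c(OC)c1OCc1ccccc1
F2 | step 9 | sodium (Z)-enolate of F1 | COc1ccc(/C=C(\[O-])N2[C@H](Cc3ccccc3)COC2=O)c(OC)c1OCc1ccccc1.[Na+]
F3 | step 9 | (R)-4-benzyl-3-[(2R,3S)-3-[4-(benzyloxy)-2-hydroxyphenyl]-2-[3-(benzyloxy)-2,4-dimethoxyphenyl]-3-{2,6-bis(benzyloxy)-4-[(triisopropylsilyl)oxy]phenyl}propanoyl]oxazolidin-2-one | COc1ccc([C@H](C(=O)N2[C@H](Cc3ccccc3)COC2=O)[C@@H](c2ccc(OCc3ccccc3)cc2O)c2c(OCc3ccccc3)cc(O[Si](C(C)C)(C(C)C)C(C)C)cc2OCc2ccccc2)c(OC)c1OCc1ccccc1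
F4 | step 17 | (2E)-1-[2,4-bis(benzyloxy)-3-{(3R,4S)-7-(benzyloxy)-3-[3-(benzyloxy)-2,4-dimethoxyphenyl]chroman-4-yl}-6-hydroxyphenyl]-3-[4-(benzyloxy)phenyl]prop-2-en-1-one | COc1ccc([C@@H]2COc3cc(OCc4ccccc4)ccc3[C@H]2c2c(OCc3ccccc3)cc(O)c(C(=O)/C=C/c3ccc(OCc4ccccc4)cc3)c2OCc2ccccc2)c(OC)c1OCc1ccccc1
F5 | step 17 | (2R)-5,7-bis(benzyloxy)-2-[4-(benzyloxy)phenyl]-6-{(3R,4S)-7-(benzyloxy)-3-[3-(benzyloxy)-2,4-dimethoxyphenyl]chroman-4-yl}chroman-4-one | COc1ccc([C@@H]2COc3cc(OCc4ccccc4)ccc3[C@H]2c2c(OCc3ccccc3)cc3c(c2OCc2ccccc2)C(=O)C[C@H](c2ccc(OCc4ccccc4)cc2)O3)c(OC)c1OCc1ccccc1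
F0 | step 2 | none | none
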